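**Retrosynthetic overview**
- The target is a 2,4-cis (2S,4S)-5,7,3',4'-tetrahydroxyflavan joined through C4 to C8 of (+)-catechin. The last step saturates C3=C4 of a nona-O-benzyl flav-3-ene and removes all benzyl groups, with C2 directing C4.
- The plan rests on one feature of the upper unit: C2 is a benzylic carbon bonded to ring oxygen O1 and to the unoxygenated methylene C3, so it has the oxidation level of an aldehyde carbon. Ring C is therefore cut at O1–C2 and C2–C3, giving 3,4-bis(benzyloxy)benzaldehyde and a phenol whose ortho substituent is a 1,1-diarylethene (C3=C4) carrying ring A and catechin C8. The two are joined by a Prins-type [5+1] annulation under a chiral Brønsted acid.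
- The diarylethene phenol comes from 8-metalated penta-O-benzylcatechin (from (+)-catechin by benzylation and C8 bromination) and 2'-allyloxy-4',6'-bis(benzyloxy)acetophenone (C4–C8 bond), followed by dehydration and deallylation.
- Ring order: the catechin rings (chiral pool) and upper rings A and B are brought in intact. Upper ring C is the only ring made, in the key step, and C2 is the only stereocentre set by a catalyst.

Key step: step 9

Assumption: the sense of induction of the chiral acid in step 9 cannot be predicted for this substrate, so the (R)-catalyst is written and its mirror image is to be used if it favours the 2R epimer.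

**Step 1**
Reactants: 1 (+)-catechin
Product: 2 5,7,3',4'-tetra-O-benzyl-(+)-catechin
Conditions: BnBr (4.4 equiv), K2CO3, DMF, 0 °C → rt
Reagents that add atoms: benzyl bromide, BrCc1ccccc1
Why: Williamson etherification, in which K2CO3 deprotonates only the four phenols, so the secondary 3-OH should stay free and both stereocentres are untouched.

**Step 2**
Reactants: 2 5,7,3',4'-tetra-O-benzyl-(+)-catechin
Product: 3 8-bromo-5,7,3',4'-tetra-O-benzyl-(+)-catechin
Conditions: NBS (1.0 equiv), CH2Cl2, −78 °C → rt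
Reagents that add atoms: N-bromosuccinimide, O=C1CCC(=O)N1Br
Why: Electrophilic aromatic bromination of the phloroglucinol-type ring A, which in tetra-O-benzyl flavan-3-ols is known to go to C8 in preference to C6.

**Step 3**
Reactants: 3 8-bromo-5,7,3',4'-tetra-O-benzyl-(+)-catechin
Product: 4 8-bromo-3,5,7,3',4'-penta-O-benzyl-(+)-catechin
Conditions: NaH, BnBr, DMF, 0 °C → rt
Reagents that add atoms: benzyl bromide, BrCc1ccccc1
Why: Williamson etherification of the secondary alkoxide caps the 3-OH, so that it can neither quench the aryl metal of step 6 nor trap cations or the aldehyde in step 9.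

**Step 4**
Reactants: 5 2',4',6'-trihydroxyacetophenone
Product: 6 2'-hydroxy-4',6'-bis(benzyloxy)acetophenone
Conditions: BnBr (2.1 equiv), K2CO3, DMF, rt
Reagents that add atoms: benzyl bromide, BrCc1ccccc1
Why: Selective Williamson etherification, in which the 4'-OH and one ortho OH react while the last ortho OH is held back by its hydrogen bond to the carbonyl group.

**Step 5**
Reactants: 6 2'-hydroxy-4',6'-bis(benzyloxy)acetophenone
Product: 7 2'-(allyloxy)-4',6'-bis(benzyloxy)acetophenone
Conditions: allyl bromide, K2CO3, DMF, 60 °C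
Reagents that add atoms: allyl bromide, C=CCBr
Why: Williamson allylation of the chelated phenol under warmer conditions gives an ether that withstands organometallic reagents and can later be removed without touching benzyl ethers.

**Step 6**
Reactants: 4 8-bromo-3,5,7,3',4'-penta-O-benzyl-(+)-catechin; 7 2'-(allyloxy)-4',6'-bis(benzyloxy)acetophenone
Product: 10 1-[2-(allyloxy)-4,6-bis(benzyloxy)phenyl]-1-(penta-O-benzylcatechin-8-yl)ethanol, via 8-lithio-penta-O-benzylcatechin 8 (not isolated), via arylcerium dichloride 9 (not isolated)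
Conditions: n-BuLi (1.05 equiv), THF, −78 °C; anhydrous CeCl3 (1.2 equiv), −78 °C; 7, −78 → 0 °C; H2O, filtration through Celite
Reagents that add atoms: n-butyllithium, [Li]CCCC; cerium trichloride, Cl[Ce](Cl)Cl
Why: Bromine–lithium exchange gives 8, transmetalation gives the less basic and more oxophilic organocerium 9, and its 1,2-addition to the ketone of 7 (organocerium addition to an enolisable ketone) should outrun deprotonation of the acetyl group; lithium and cerium are carried only by 8 and 9 and are lost as salts on aqueous work-up, and the carbinol carbon forms as both epimers, which is of no consequence because step 7 makes it trigonal.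

**Step 7**
Reactants: 10 1-[2-(allyloxy)-4,6-bis(benzyloxy)phenyl]-1-(penta-O-benzylcatechin-8-yl)ethanol
Product: 11 1-[2-(allyloxy)-4,6-bis(benzyloxy)phenyl]-1-(penta-O-benzylcatechin-8-yl)ethene
Conditions: PPTS (5 mol%), 4 Å MS, PhMe, 50 °C
Reagents that add atoms: none
Why: Acid-catalysed E1 dehydration through a diarylmethyl cation stabilised by two trioxygenated rings, which can lose a proton only from the methyl group and so should give the 1,1-diarylethene alone.

**Step 8**
Reactants: 11 1-[2-(allyloxy)-4,6-bis(benzyloxy)phenyl]-1-(penta-O-benzylcatechin-8-yl)ethene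
Product: 12 2-[1-(penta-O-benzylcatechin-8-yl)vinyl]-3,5-bis(benzyloxy)phenol
Conditions: Pd(PPh3)4 (5 mol%), morpholine (10 equiv), THF, rt
Reagents that add atoms: none
Why: Tsuji–Trost deallylation, in which zerovalent palladium ionises the aryl allyl ether to a π-allyl complex and the phenoxide, and morpholine captures the allyl group, under neutral conditions that should spare the benzyl ethers and the acid-sensitive diarylethene.

**Step 9**
Reactants: 12 2-[1-(penta-O-benzylcatechin-8-yl)vinyl]-3,5-bis(benzyloxy)phenol; 13 3,4-bis(benzyloxy)benzaldehyde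
Product: 16 (2S)-4-(penta-O-benzylcatechin-8-yl)-5,7,3',4'-tetrakis(benzyloxy)flav-3-ene, via aryl oxocarbenium ion 14 (not isolated), via C4 diarylmethyl cation 15 (not isolated)
Conditions: 13 (1.5 equiv), (R)-3,3'-bis(2,4,6-triisopropylphenyl)-1,1'-binaphthyl-2,2'-diyl N-triflylphosphoramide (10 mol%), 5 Å MS, PhMe (dilute), −40 → −20 °C; Et3N quench at low temperature
Reagents that add atoms: none
Why: Proposed new method: the phenol of 12 and aldehyde 13 should condense under the chiral acid to a hemiacetal that ionises to oxocarbenium ion 14 (O1–C2 formed), held as a contact ion pair with the phosphoramide anion and stabilised by the para-benzyloxy group. The CH2 terminus of the diarylethene then attacks C2 (C2–C3 formed) and closes ring C in a 6-endo-trig mode with respect to the alkene; this mode places the charge at C4 of 15, between two trioxygenated rings, whereas 5-exo attack through the inner alkene carbon would leave a primary cation and is excluded. Loss of H3 from 15 to the catalyst anion gives the flav-3-ene and returns the acid, so the step is a Prins cyclisation ended by elimination. The closest known reaction types are acid-catalysed Prins cyclisations of oxocarbenium ions onto 1,1-disubstituted alkenes, chiral-acid-catalysed oxa-Pictet–Spengler reactions and chiral N-triflylphosphoramide-catalysed closures of 1,3-diarylallyl cations onto phenols to give 2,4-diaryl-2H-chromenes. The one new stereocentre, C2, has to be set by the chiral counter-anion shielding one face of the oxocarbenium carbon, because the catechin stereocentres are too far away to help; since the catechin unit is enantiopure, a minor C2 epimer is a diastereomer and should be removable by chromatography. The step needs ring closure at the alkene to win over Friedel–Crafts attack of the aldehyde on the free ring positions, which the proximity of the alkene to the phenol-bound oxocarbenium ion and its high nucleophilicity should secure.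

**Step 10**
Reactants: 16 (2S)-4-(penta-O-benzylcatechin-8-yl)-5,7,3',4'-tetrakis(benzyloxy)flav-3-ene
Product: 17 CNP0180676.1
Conditions: H2 (4 bar), Pd(OH)2/C, THF–MeOH, rt
Reagents that add atoms: none
Why: Heterogeneous catalytic hydrogenation adds both hydrogens to C3=C4 from the face opposite the allylic C2 aryl group, so H4 ends up trans to that aryl and the catechin unit cis to it (2,4-cis, 4S), while hydrogenolysis removes the nine benzyl ethers and should leave the flavan C2–O1 bonds intact as in other flavan debenzylations.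

**Compound list**
1 | (+)-catechin, (2R,3S)-2-(3,4-dihydroxyphenyl)chroman-3,5,7-triol | Oc1cc(O)c2c(c1)O[C@H](c1ccc(O)c(O)c1)[C@@H](O)C2 | starting material
2 | 5,7,3',4'-tetra-O-benzyl-(+)-catechin | c1ccccc1COc2cc(OCc3ccccc3)c4c(c2)O[C@H](c2ccc(OCc3ccccc3)c(OCc3ccccc3)c2)[C@@H](O)C4 | intermediate
3 | 8-bromo-5,7,3',4'-tetra-O-benzyl-(+)-catechin | Brc1c(OCc2ccccc2)cc(OCc2ccccc2)c3c1O[C@H](c1ccc(OCc2ccccc2)c(OCc2ccccc2)c1)[C@@H](O)C3 | intermediate
4 | 8-bromo-3,5,7,3',4'-penta-O-benzyl-(+)-catechin | Brc1c(OCc2ccccc2)cc(OCc2ccccc2)c3c1O[C@H](c1ccc(OCc2ccccc2)c(OCc2ccccc2)c1)[C@@H](OCc1ccccc1)C3 | intermediate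
5 | 2',4',6'-trihydroxyacetophenone | CC(=O)c1c(O)cc(O)cc1O | starting material
6 | 2'-hydroxy-4',6'-bis(benzyloxy)acetophenone | CC(=O)c1c(O)cc(OCc2ccccc2)cc1OCc1ccccc1 | intermediate
7 | 2'-(allyloxy)-4',6'-bis(benzyloxy)acetophenone | CC(=O)c1c(OCC=C)cc(OCc2ccccc2)cc1OCc1ccccc1 | intermediate
8 | 8-lithio-penta-O-benzylcatechin | [Li]c1c(OCc2ccccc2)cc(OCc2ccccc2)c3c1O[C@H](c1ccc(OCc2ccccc2)c(OCc2ccccc2)c1)[C@@H](OCc1ccccc1)C3 | intermediate (not isolated)
9 | (penta-O-benzylcatechin-8-yl)cerium dichloride | Cl[Ce](Cl)c1c(OCc2ccccc2)cc(OCc2ccccc2)c3c1O[C@H](c1ccc(OCc2ccccc2)c(OCc2ccccc2)c1)[C@@H](OCc1ccccc1)C3 | intermediate (not isolated)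
10 | 1-[2-(allyloxy)-4,6-bis(benzyloxy)phenyl]-1-(penta-O-benzylcatechin-8-yl)ethanol, both epimers at the carbinol carbon | CC(O)(c1c(OCC=C)cc(OCc2ccccc2)cc1OCc1ccccc1)c1c(OCc2ccccc2)cc(OCc2ccccc2)c3c1O[C@H](c1ccc(OCc2ccccc2)c(OCc2ccccc2)c1)[C@@H](OCc1ccccc1)C3 | intermediate
11 | 1-[2-(allyloxy)-4,6-bis(benzyloxy)phenyl]-1-(penta-O-benzylcatechin-8-yl)ethene | C=C(c1c(OCC=C)cc(OCc2ccccc2)cc1OCc1ccccc1)c1c(OCc2ccccc2)cc(OCc2ccccc2)c3c1O[C@H](c1ccc(OCc2ccccc2)c(OCc2ccccc2)c1)[C@@H](OCc1ccccc1)C3 | intermediate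
12 | 2-[1-(penta-O-benzylcatechin-8-yl)vinyl]-3,5-bis(benzyloxy)phenol | C=C(c1c(O)cc(OCc2ccccc2)cc1OCc1ccccc1)c1c(OCc2ccccc2)cc(OCc2ccccc2)c3c1O[C@H](c1ccc(OCc2ccccc2)c(OCc2ccccc2)c1)[C@@H](OCc1ccccc1)C3 | intermediate
13 | 3,4-bis(benzyloxy)benzaldehyde | O=Cc1ccc(OCc2ccccc2)c(OCc2ccccc2)c1 | starting material
14 | aryl oxocarbenium ion from 12 and 13 (cation, counter-ion the catalyst anion) | C=C(c1c([O+]=Cc2ccc(OCc3ccccc3)c(OCc3ccccc3)c2)cc(OCc2ccccc2)cc1OCc1ccccc1)c1c(OCc2ccccc2)cc(OCc2ccccc2)c3c1O[C@H](c1ccc(OCc2ccccc2)c(OCc2ccccc2)c1)[C@@H](OCc1ccccc1)C3 | intermediate (not isolated)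
15 | (2S)-4-(penta-O-benzylcatechin-8-yl)-5,7,3',4'-tetrakis(benzyloxy)flavan-4-ylium ion (cation, counter-ion the catalyst anion) | c1ccccc1COc1cc(OCc2ccccc2)c2c(c1)O[C@H](c1ccc(OCc3ccccc3)c(OCc3ccccc3)c1)C[C+]2c1c(OCc2ccccc2)cc(OCc2ccccc2)c3c1O[C@H](c1ccc(OCc2ccccc2)c(OCc2ccccc2)c1)[C@@H](OCc1ccccc1)C3 | intermediate (not isolated)
16 | (2S)-4-(penta-O-benzylcatechin-8-yl)-5,7,3',4'-tetrakis(benzyloxy)flav-3-ene | c1ccccc1COc1cc(OCc2ccccc2)c2c(c1)O[C@H](c1ccc(OCc3ccccc3)c(OCc3ccccc3)c1)C=C2c1c(OCc2ccccc2)cc(OCc2ccccc2)c3c1O[C@H](c1ccc(OCc2ccccc2)c(OCc2ccccc2)c1)[C@@H](OCc1ccccc1)C3 | intermediate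
17 | (2S,4S)-2-(3,4-dihydroxyphenyl)-4-[(2R,3S)-2-(3,4-dihydroxyphenyl)-3,5,7-trihydroxychroman-8-yl]chroman-5,7-diol (2,4-cis) | Oc1cc(O)c2c(c1)O[C@H](c1ccc(O)c(O)c1)C[C@@H]2c1c(O)cc(O)c2c1O[C@H](c1ccc(O)c(O)c1)[C@@H](O)C2 | target

**Step count**
Total: 10 steps. Longest linear sequence: 8 steps (steps 1, 2, 3, 6, 7, 8, 9, 10 from (+)-catechin).

**Steps most likely to fail**

1. Step 9 (proposed new method). Three processes threaten it: weak facial discrimination at the oxocarbenium carbon by the chiral anion, Friedel–Crafts attack of the activated aldehyde on the free ring positions, and acid-induced ionisation of the C2–O1 bond of the product, which would scramble C2. The fallback replaces the Prins annulation by known flavanone chemistry; it sets out from 6 and rejoins the route at 16. Compound 6 is condensed with N,N-dimethylformamide dimethyl acetal to the enaminone (E)-3-(dimethylamino)-1-[2-hydroxy-4,6-bis(benzyloxy)phenyl]prop-2-en-1-one F1. Acid then closes F1 to 5,7-bis(benzyloxy)chromen-4-one F2. Asymmetric conjugate addition of purchased 3,4-bis(benzyloxy)phenylboronic acid, catalysed by Pd(OCOCF3)2 and a tert-butyl pyridine–oxazoline ligand of the hand that gives 2S, should deliver (2S)-5,7-bis(benzyloxy)-2-[3,4-bis(benzyloxy)phenyl]chroman-4-one F3. The organocerium 9, made from 4 as in step 6, adds to the C4 ketone to give (2S)-4-(penta-O-benzylcatechin-8-yl)-5,7,3',4'-tetrakis(benzyloxy)flavan-4-ol F4. Dehydration with PPTS then gives 16.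

2. Step 10. Hydrogen uptake at the hindered trisubstituted alkene may be slow, the allylic and benzylic C2–O1 bond may be hydrogenolysed before the alkene is saturated, and the facial bias from C2 may be insufficient. The fallback separates the two tasks; it sets out from 16 and rejoins at 17. Homogeneous hydrogenation with [Ir(cod)(PCy3)(py)]PF6 and H2 in CH2Cl2 reduces only C3=C4 and leaves the benzyl ethers in place. This gives (2S,4S)-4-(penta-O-benzylcatechin-8-yl)-5,7,3',4'-tetrakis(benzyloxy)flavan F5, from which a C4 epimer, being a diastereomer, could be removed by chromatography if substrate control is weak. Ordinary hydrogenolysis of F5 over Pd(OH)2/C then gives 17.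

3. Step 6. Proton transfer from the acetyl group to the hindered aryl metal, and steric retardation of the addition, would return debrominated catechin ether. The fallback uses a non-enolisable aldehyde and a small nucleophile; it sets out from 4 (through 8) and rejoins at 10. Purchased 2,4,6-trihydroxybenzaldehyde is dibenzylated to 2-hydroxy-4,6-bis(benzyloxy)benzaldehyde F6 and allylated to 2-(allyloxy)-4,6-bis(benzyloxy)benzaldehyde F7. Aryllithium 8 adds to F7 to give [2-(allyloxy)-4,6-bis(benzyloxy)phenyl](penta-O-benzylcatechin-8-yl)methanol F8. Oxidation with MnO2 gives [2-(allyloxy)-4,6-bis(benzyloxy)phenyl](penta-O-benzylcatechin-8-yl)methanone F9. Addition of MeLi to F9 gives carbinol 10.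

**Further compounds**
F1 | step 9 | (E)-3-(dimethylamino)-1-[2-hydroxy-4,6-bis(benzyloxy)phenyl]prop-2-en-1-one | CN(C)/C=C/C(=O)c1c(O)cc(OCc2ccccc2)cc1OCc1ccccc1
F2 | step 9 | 5,7-bis(benzyloxy)chromen-4-one | O=c1ccoc2cc(OCc3ccccc3)cc(OCc3ccccc3)c12
F3 | step 9 | (2S)-5,7-bis(benzyloxy)-2-[3,4-bis(benzyloxy)phenyl]chroman-4-one | c1ccccc1COc1cc(OCc2ccccc2)c2c(c1)O[C@H](c1ccc(OCc3ccccc3)c(OCc3ccccc3)c1)CC2=O
F4 | step 9 | (2S)-4-(penta-O-benzylcatechin-8-yl)-5,7,3',4'-tetrakis(benzyloxy)flavan-4-ol, either C4 epimer | c1ccccc1COc1cc(OCc2ccccc2)c2c(c1)O[C@H](c1ccc(OCc3ccccc3)c(OCc3ccccc3)c1)CC2(O)c1c(OCc2ccccc2)cc(OCc2ccccc2)c3c1O[C@H](c1ccc(OCc2ccccc2)c(OCc2ccccc2)c1)[C@@H](OCc1ccccc1)C3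
F5 | step 10 | (2S,4S)-4-(penta-O-benzylcatechin-8-yl)-5,7,3',4'-tetrakis(benzyloxy)flavan | c1ccccc1COc1cc(OCc2ccccc2)c2c(c1)O[C@H](c1ccc(OCc3ccccc3)c(OCc3ccccc3)c1)C[C@@H]2c1c(OCc2ccccc2)cc(OCc2ccccc2)c3c1O[C@H](c1ccc(OCc2ccccc2)c(OCc2ccccc2)c1)[C@@H](OCc1ccccc1)C3
F6 | step 6 | 2-hydroxy-4,6-bis(benzyloxy)benzaldehyde | O=Cc1c(O)cc(OCc2ccccc2)cc1OCc1ccccc1
F7 | step 6 | 2-(allyloxy)-4,6-bis(benzyloxy)benzaldehyde | O=Cc1c(OCC=C)cc(OCc2ccccc2)cc1OCc1ccccc1
F8 | step 6 | [2-(allyloxy)-4,6-bis(benzyloxy)phenyl](penta-O-benzylcatechin-8-yl)methanol, both carbinol epimers | OC(c1c(OCC=C)cc(OCc2ccccc2)cc1OCc1ccccc1)c1c(OCc2ccccc2)cc(OCc2ccccc2)c3c1O[C@H](c1ccc(OCc2ccccc2)c(OCc2ccccc2)c1)[C@@H](OCc1ccccc1)C3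
F9 | step 6 | [2-(allyloxy)-4,6-bis(benzyloxy)phenyl](penta-O-benzylcatechin-8-yl)methanone | O=C(c1c(OCC=C)cc(OCc2ccccc2)cc1OCc1ccccc1)c1c(OCc2ccccc2)cc(OCc2ccccc2)c3c1O[C@H](c1ccc(OCc2ccccc2)c(OCc2ccccc2)c1)[C@@H](OCc1ccccc1)C3
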